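The ten-membered carbocycle C1–C10 is reached by contraction of a twelve-membered ring. Its C8–C9 bond links an oxygenated carbon next to the C7 carbonyl (the later butenolide β-carbon) to the allylic CH2 of the C1=C10–C14HO enal: an enolate–allyl pair. In the precursor C9 is tied to C8 through O–C(=O), a macrocyclic allyl β-keto lactone from acylketene lactonisation. Pd(0) ionises the allyl ester, CO2 leaves and the C8 enolate closes on C9; both C8 epimers converge and the C6-oxy C7-ketone needed for the butenolide (intramolecular HWE) results. C4/C5 come from Sharpless epoxidation of geraniol, C6 from a Felkin addition.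

Key step: step 15

Remark: atom labels follow germacrane numbering (ring C1–C10; C1=C10 enal alkene, C4/C5 epoxide, C6 lactone oxygen, C7 butenolide β-carbon, C8 isovalerate; C11/C12/C13 butenolide α-carbon, carbonyl and acetoxymethyl; C14 formyl; C15 methyl). Compounds 4, 9, 10, 16 and 27 are assumed to be purchasable. PMB = 4-methoxybenzyl, TBS = tert-butyldimethylsilyl, TES = triethylsilyl.

Step 1
Reactants: 1 geraniol
Product: 2 (2R,3R)-2,3-epoxygeraniol
Conditions: Ti(OiPr)4 (5 mol%), D-(−)-diethyl tartrate (6 mol%), t-BuOOH, 4 Å MS, CH2Cl2, −20 °C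
Reagents that add atoms: tert-butyl hydroperoxide, CC(C)(C)OO
Why: Sharpless asymmetric epoxidation of the allylic alcohol, in which the D-(−)-tartrate complex should deliver oxygen to the face that gives the (2R,3R)-epoxide (C4 and C5 of the target) while the remote alkene, not being an allylic alcohol, is left alone.

Step 2
Reactants: 2 (2R,3R)-2,3-epoxygeraniol
Product: 3 (2S,3R)-epoxygeranial
Conditions: TPAP (5 mol%), NMO, 4 Å MS, CH2Cl2, rt
Reagents that add atoms: none
Why: Ley–Griffith oxidation of the primary epoxy alcohol to the aldehyde under neutral conditions that should neither open nor epimerise the epoxide.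

Step 3
Reactants: 3 (2S,3R)-epoxygeranial; 4 1,3-dithiane
Product: 6 (S)-(1,3-dithian-2-yl) epoxy carbinol, via 2-lithio-1,3-dithiane 5 (not isolated)
Conditions: 4, n-BuLi, THF, −30 °C; then 3, −78 °C; aq NH4Cl
Reagents that add atoms: none
Why: Corey–Seebach acyl-anion addition, in which Felkin–Anh attack of the non-chelating lithium reagent anti to the epoxide C5–O bond should give the anti (erythro) epoxy carbinol and so set C6.

Step 4
Reactants: 6 (S)-(1,3-dithian-2-yl) epoxy carbinol
Product: 7 TBS ether of 6
Conditions: TBSOTf, 2,6-lutidine, CH2Cl2, −78 °C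
Reagents that add atoms: tert-butyldimethylsilyl triflate, CC(C)(C)[Si](C)(C)OS(=O)(=O)C(F)(F)F
Why: silylation of the hindered secondary alcohol under buffered low-temperature conditions that the epoxide and dithiane should tolerate.

Step 5
Reactants: 7 TBS ether of 6
Product: 8 (S)-α-silyloxy epoxy aldehyde (C7 aldehyde)
Conditions: MeI, CaCO3, MeCN/H2O (9:1), 45 °C
Reagents that add atoms: water, O
Why: alkylative dithioacetal hydrolysis (S-methylation, ring opening, hydrolysis) under buffered non-oxidising conditions that should spare the trisubstituted alkene, the epoxide and the C6 configuration.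

Step 6
Reactants: 9 4-methoxybenzyl alcohol; 10 tert-butyl bromoacetate
Product: 11 tert-butyl 2-[(4-methoxybenzyl)oxy]acetate
Conditions: NaH, THF, 0 °C; then 10, Bu4NI (cat.), 0 °C → rt
Reagents that add atoms: none
Why: Williamson ether synthesis on a reactive α-bromo ester whose tert-butyl group suppresses transesterification.

Step 7
Reactants: 8 (S)-α-silyloxy epoxy aldehyde; 11 tert-butyl 2-[(4-methoxybenzyl)oxy]acetate
Product: 13 β-hydroxy ester (C7/C8 diastereomer mixture), via lithium ester enolate 12 (not isolated)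
Conditions: 11, LDA, THF, −78 °C; then 8, −78 °C; aq NH4Cl
Reagents that add atoms: none
Why: glycolate aldol addition of a lithium ester enolate to the aldehyde, whose new C7 and C8 centres need no control because C7 is oxidised in step 8 and C8 is reset in step 15.

Step 8
Reactants: 13 β-hydroxy ester
Product: 14 α-PMB-oxy β-keto tert-butyl ester (C8 epimers)
Conditions: Dess–Martin periodinane, pyridine, CH2Cl2, 0 °C → rt
Reagents that add atoms: none
Why: Dess–Martin oxidation of the secondary carbinol under buffered conditions gives the β-keto ester without touching the alkene, the epoxide or the PMB ether.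

Step 9
Reactants: 14 α-PMB-oxy β-keto tert-butyl ester
Product: 15 C1 aldehyde
Conditions: OsO4 (2 mol%), NaIO4, 2,6-lutidine, dioxane/H2O (3:1), rt
Reagents that add atoms: sodium periodate, [Na+].[O-]I(=O)(=O)=O
Why: Lemieux–Johnson cleavage of the only C=C bond (the isopropylidene terminus) should unveil the C1 aldehyde without the arene oxidation that ozone could cause at the PMB ether.

Step 10
Reactants: 16 (2-hydroxyethyl)triphenylphosphonium bromide
Product: 17 triphenyl[2-(triethylsilyloxy)ethyl]phosphonium bromide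
Conditions: Et3SiCl, imidazole, CH2Cl2, 0 °C → rt
Reagents that add atoms: chlorotriethylsilane, CC[Si](Cl)(CC)CC
Why: standard O-silylation, which gives the future C9 oxygen a group removable later in the presence of the secondary TBS ether.

Step 11
Reactants: 17 triphenyl[2-(triethylsilyloxy)ethyl]phosphonium bromide
Product: 19 3-(triethylsilyloxy)-2-(triphenylphosphoranylidene)propanal, via silyloxyethylidene ylide 18 (not isolated)
Conditions: NaHMDS (2 equiv), THF, −78 °C; then HCO2Et, −78 °C → rt
Reagents that add atoms: ethyl formate, CCOC=O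
Why: C-formylation of a non-stabilised phosphorus ylide with a formate ester, the second equivalent of base converting the formylphosphonium into the stabilised formyl ylide, with low temperature chosen to disfavour β-elimination of silanolate.

Step 12
Reactants: 15 C1 aldehyde; 19 3-(triethylsilyloxy)-2-(triphenylphosphoranylidene)propanal
Product: 20 (E)-enal with C9–OTES arm
Conditions: toluene, 70 °C
Reagents that add atoms: none
Why: Wittig olefination with a stabilised α-branched formyl ylide, which should react only with the aldehyde (not the C7 ketone or the acidic β-keto ester) and give the (E)-enal, i.e. C14HO trans and the C9 arm cis to the C2 chain as the ring-cis C1=C10 bond requires.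

Step 13
Reactants: 20 (E)-enal with C9–OTES arm
Product: 21 seco hydroxy β-keto ester (free C9–OH)
Conditions: HF·pyridine, pyridine, THF, 0 °C
Reagents that add atoms: none
Why: buffered fluoride desilylation should cleave the primary allylic TES ether much faster than the hindered secondary TBS ether at C6.

Step 14
Reactants: 21 seco hydroxy β-keto ester
Product: 23 twelve-membered α-PMB-oxy β-keto lactone (C8 epimers), via acylketene 22 (not isolated)
Conditions: toluene, reflux, 1 mM (slow addition), 4 Å MS
Reagents that add atoms: none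
Why: thermal retro-ene loss of tert-butanol from the β-keto tert-butyl ester gives an α-alkoxy acylketene that the C9 hydroxyl should trap at high dilution (acylketene macrolactonisation), and the C8 epimer mixture is erased in the next step.

Step 15
Reactants: 23 twelve-membered α-PMB-oxy β-keto lactone
Product: 25 ten-membered (8S)-α-PMB-oxy ketone, via allylpalladium enolate 24 (not isolated)
Conditions: Pd2(dba)3·CHCl3 (5 mol%), (R,R)-DACH-phenyl bis(2-diphenylphosphinobenzamide) ligand (12 mol%), degassed 1,4-dioxane, 2 mM, 25 °C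
Reagents that add atoms: none
Why: Proposed new method: Pd(0) ionises the endocyclic allylic C9–O ester bond of 23 to a 2-formyl-π-allylpalladium β-keto carboxylate, CO2 is lost, and the resulting α-alkoxy enolate (C8 now planar, so both C8 epimers of 23 converge) bonds through carbon to the allyl terminus C9 and releases Pd(0), which excises O–C(=O) from the twelve-membered ring. The closest known reaction type is the Tsuji–Saegusa decarboxylative allylic alkylation of acyclic allyl β-keto esters, including its ligand-controlled form for α-oxygenated enolates, together with decarboxylative ring contractions of small vinyl heterocycles and Tsuji–Trost macrocyclisations; it has not been shown on a macrocyclic allyl β-keto lactone. The ten-membered ring closes by attack at the unsubstituted terminus C9, which keeps C10=C1 endocyclic (endo mode with respect to the allyl unit), rather than at C1, which would give an eight-membered ring with an exocyclic formylvinyl group. The C8 stereocentre is set by the chiral diphosphine, which should differentiate the faces of the O,O-chelated (Z)-enolate as in ligand-controlled allylations of α-oxy ketone enolates (the ligand enantiomer being the one matched to 8S), and the ring-cis C1=C10 geometry is carried over from the anti π-allyl that the (E)-enal gives and is the one a ten-membered ring accommodates. The step needs C- over O-allylation, C9 over C1 attack and recombination faster than proton transfer to the C6 side (which would open the epoxide); the soft palladium enolate, the unhindered CH2 terminus, high dilution and base-free conditions are expected to secure these.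

Step 16
Reactants: 25 ten-membered (8S)-α-PMB-oxy ketone
Product: 26 C6-hydroxy ketone
Conditions: HF·pyridine, pyridine, THF, 0 °C → rt
Reagents that add atoms: none
Why: buffered fluoride cleavage of the only silyl ether should free the C6 hydroxyl without base that could enolise the ketone towards the epoxide.

Step 17
Reactants: 27 ethyl 2-(diethoxyphosphoryl)acrylate; 9 4-methoxybenzyl alcohol
Product: 28 ethyl 2-(diethoxyphosphoryl)-3-[(4-methoxybenzyl)oxy]propanoate
Conditions: t-BuOK (5 mol%), THF, 0 °C
Reagents that add atoms: none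
Why: base-catalysed oxa-Michael addition of the alcohol to the doubly activated vinylphosphonate installs the protected C13 oxygen on the phosphonate reagent.

Step 18
Reactants: 28 ethyl 2-(diethoxyphosphoryl)-3-[(4-methoxybenzyl)oxy]propanoate
Product: 29 2-(diethoxyphosphoryl)-3-[(4-methoxybenzyl)oxy]propanoic acid
Conditions: LiOH, THF/H2O, 0 °C; then aq HCl to pH 3
Reagents that add atoms: lithium hydroxide, [Li+].[OH-]
Why: saponification of the carboxylic ester at low temperature, where the phosphonate esters and the poorly leaving β-alkoxide should survive.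

Step 19
Reactants: 26 C6-hydroxy ketone; 29 2-(diethoxyphosphoryl)-3-[(4-methoxybenzyl)oxy]propanoic acid
Product: 30 C6 phosphonoacyl ester
Conditions: DCC, DMAP (cat.), CH2Cl2, 0 °C
Reagents that add atoms: none
Why: Steglich esterification acylates the only free hydroxyl (C6) under near-neutral conditions and places the phosphonate carbon (C11) five atoms from the C7 ketone.

Step 20
Reactants: 30 C6 phosphonoacyl ester
Product: 31 8,13-bis-PMB butenolide
Conditions: LiCl, i-Pr2NEt, MeCN, 0 °C → rt
Reagents that add atoms: none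
Why: intramolecular Horner–Wadsworth–Emmons reaction under Masamune–Roush conditions closes the butenolide by forming the tetrasubstituted C7=C11 bond, the five-membered closure on the ketone being expected to outrun any reaction at the remote enal.

Step 21
Reactants: 31 8,13-bis-PMB butenolide
Product: 32 8,13-diol
Conditions: DDQ, CH2Cl2/pH 7 buffer, 0 °C
Reagents that add atoms: none
Why: oxidative cleavage of both PMB ethers with DDQ under buffered conditions, which the epoxide, enal and butenolide should tolerate.

Step 22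
Reactants: 32 8,13-diol
Product: 33 13-acetate 8-alcohol
Conditions: AcCl, 2,4,6-collidine, CH2Cl2, −78 °C
Reagents that add atoms: acetyl chloride, CC(Cl)=O
Why: selective acylation of the primary C13 hydroxyl over the hindered secondary C8 hydroxyl with a weak hindered base at low temperature.

Step 23
Reactants: 33 13-acetate 8-alcohol
Product: 34 target (CNP0289605.1)
Conditions: isovaleric anhydride, pyridine, DMAP (cat.), CH2Cl2, 0 °C
Reagents that add atoms: isovaleric anhydride, CC(C)CC(=O)OC(=O)CC(C)C
Why: DMAP-catalysed esterification of the C8 alcohol with retention of configuration completes the target.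

Compound list
1 | geraniol, (2E)-3,7-dimethylocta-2,6-dien-1-ol | CC(C)=CCC/C(C)=C/CO | starting material
2 | (2R,3R)-2,3-epoxygeraniol, [(2R,3R)-3-methyl-3-(4-methylpent-3-en-1-yl)oxiran-2-yl]methanol | CC(C)=CCC[C@@]1(C)O[C@@H]1CO | intermediate
3 | (2S,3R)-3-methyl-3-(4-methylpent-3-en-1-yl)oxirane-2-carbaldehyde (epoxygeranial) | CC(C)=CCC[C@@]1(C)O[C@@H]1C=O | intermediate
4 | 1,3-dithiane | C1CSCSC1 | starting material
5 | 2-lithio-1,3-dithiane | [Li]C1SCCCS1 | intermediate
6 | (S)-(1,3-dithian-2-yl)[(2R,3R)-3-methyl-3-(4-methylpent-3-en-1-yl)oxiran-2-yl]methanol | CC(C)=CCC[C@@]1(C)O[C@@H]1[C@@H](C2SCCCS2)O | intermediate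
7 | tert-butyldimethylsilyl ether of 6 | CC(C)=CCC[C@@]1(C)O[C@@H]1[C@@H](C2SCCCS2)O[Si](C)(C)C(C)(C)C | intermediate
8 | (2S)-2-(tert-butyldimethylsilyloxy)-2-[(2R,3R)-3-methyl-3-(4-methylpent-3-en-1-yl)oxiran-2-yl]acetaldehyde | CC(C)=CCC[C@@]1(C)O[C@@H]1[C@@H](C=O)O[Si](C)(C)C(C)(C)C | intermediate
9 | 4-methoxybenzyl alcohol | COc1ccc(CO)cc1 | starting material
10 | tert-butyl bromoacetate | CC(C)(C)OC(=O)CBr | starting material
11 | tert-butyl 2-[(4-methoxybenzyl)oxy]acetate | COc1ccc(COCC(=O)OC(C)(C)C)cc1 | intermediate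
12 | lithium enolate of 11 | COc1ccc(COC=C(O[Li])OC(C)(C)C)cc1 | intermediate
13 | tert-butyl 4-(TBS-oxy)-3-hydroxy-2-(PMB-oxy)-4-[(2R,3R)-3-methyl-3-(4-methylpent-3-en-1-yl)oxiran-2-yl]butanoate, C6 as in 8, C7/C8 mixture | CC(C)=CCC[C@@]1(C)O[C@@H]1[C@@H](C(O)C(OCc2ccc(OC)cc2)C(=O)OC(C)(C)C)O[Si](C)(C)C(C)(C)C | intermediate
14 | tert-butyl (4S)-4-(TBS-oxy)-2-(PMB-oxy)-4-[(2R,3R)-3-methyl-3-(4-methylpent-3-en-1-yl)oxiran-2-yl]-3-oxobutanoate, C8 epimers | CC(C)=CCC[C@@]1(C)O[C@@H]1[C@@H](C(=O)C(OCc2ccc(OC)cc2)C(=O)OC(C)(C)C)O[Si](C)(C)C(C)(C)C | intermediate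
15 | tert-butyl (4S)-4-(TBS-oxy)-2-(PMB-oxy)-4-[(2R,3R)-3-methyl-3-(3-oxopropyl)oxiran-2-yl]-3-oxobutanoate | O=CCC[C@@]1(C)O[C@@H]1[C@@H](C(=O)C(OCc2ccc(OC)cc2)C(=O)OC(C)(C)C)O[Si](C)(C)C(C)(C)C | intermediate
16 | (2-hydroxyethyl)triphenylphosphonium bromide | OCC[P+](c1ccccc1)(c1ccccc1)c1ccccc1.[Br-] | starting material
17 | triphenyl[2-(triethylsilyloxy)ethyl]phosphonium bromide | CC[Si](CC)(CC)OCC[P+](c1ccccc1)(c1ccccc1)c1ccccc1.[Br-] | intermediate
18 | [2-(triethylsilyloxy)ethylidene]triphenylphosphorane | CC[Si](CC)(CC)OCC=P(c1ccccc1)(c1ccccc1)c1ccccc1 | intermediate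
19 | 3-(triethylsilyloxy)-2-(triphenylphosphoranylidene)propanal | CC[Si](CC)(CC)OCC(C=O)=P(c1ccccc1)(c1ccccc1)c1ccccc1 | intermediate
20 | tert-butyl (4S)-4-(TBS-oxy)-4-{(2R,3R)-3-[(3E)-4-formyl-5-(triethylsilyloxy)pent-3-en-1-yl]-3-methyloxiran-2-yl}-2-(PMB-oxy)-3-oxobutanoate | O=C/C(CO[Si](CC)(CC)CC)=C/CC[C@@]1(C)O[C@@H]1[C@@H](C(=O)C(OCc2ccc(OC)cc2)C(=O)OC(C)(C)C)O[Si](C)(C)C(C)(C)C | intermediate
21 | tert-butyl (4S)-4-(TBS-oxy)-4-{(2R,3R)-3-[(3E)-4-formyl-5-hydroxypent-3-en-1-yl]-3-methyloxiran-2-yl}-2-(PMB-oxy)-3-oxobutanoate | O=C/C(CO)=C/CC[C@@]1(C)O[C@@H]1[C@@H](C(=O)C(OCc2ccc(OC)cc2)C(=O)OC(C)(C)C)O[Si](C)(C)C(C)(C)C | intermediate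
22 | α-(PMB-oxy) acylketene from 21 | O=C/C(CO)=C/CC[C@@]1(C)O[C@@H]1[C@@H](C(=O)C(OCc2ccc(OC)cc2)=C=O)O[Si](C)(C)C(C)(C)C | intermediate
23 | twelve-membered β-keto lactone: ring C9–O–C(=O)–C8(OPMB)–C7(=O)–C6(OTBS)–C5–C4(epoxide)–C3–C2–C1=C10(CHO); (4R,5R,6S), ring-cis C1=C10, C8 epimers | O=C/C1=C/CC[C@@]2(C)O[C@@H]2[C@H](O[Si](C)(C)C(C)(C)C)C(=O)C(OCc3ccc(OC)cc3)C(=O)OC1 | intermediate
24 | allylpalladium enolate from 23 after loss of CO2, drawn as the η1-allyl O-bound form without ligand | O=C/C1=C/CC[C@@]2(C)O[C@@H]2[C@H](O[Si](C)(C)C(C)(C)C)C(=COCc3ccc(OC)cc3)O[Pd]C1 | intermediate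
25 | ten-membered ketone: (4R,5R,6S,8S)-4,5-epoxy-8-(PMB-oxy)-6-(TBS-oxy)-7-oxogermacr-1(10)-en-14-al, ring-cis C1=C10 | O=C/C1=C/CC[C@@]2(C)O[C@@H]2[C@H](O[Si](C)(C)C(C)(C)C)C(=O)[C@@H](OCc3ccc(OC)cc3)C1 | intermediate
26 | (4R,5R,6S,8S)-4,5-epoxy-6-hydroxy-8-(PMB-oxy)-7-oxogermacr-1(10)-en-14-al | O=C/C1=C/CC[C@@]2(C)O[C@@H]2[C@H](O)C(=O)[C@@H](OCc3ccc(OC)cc3)C1 | intermediate
27 | ethyl 2-(diethoxyphosphoryl)acrylate | C=C(C(=O)OCC)P(=O)(OCC)OCC | starting material
28 | ethyl 2-(diethoxyphosphoryl)-3-[(4-methoxybenzyl)oxy]propanoate | CCOC(=O)C(COCc1ccc(OC)cc1)P(=O)(OCC)OCC | intermediate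
29 | 2-(diethoxyphosphoryl)-3-[(4-methoxybenzyl)oxy]propanoic acid | OC(=O)C(COCc1ccc(OC)cc1)P(=O)(OCC)OCC | intermediate
30 | C6 ester of 26 with acid 29 (phosphonate carbon unspecified) | O=C/C1=C/CC[C@@]2(C)O[C@@H]2[C@H](OC(=O)C(COCc3ccc(OC)cc3)P(=O)(OCC)OCC)C(=O)[C@@H](OCc3ccc(OC)cc3)C1 | intermediate
31 | (4R,5R,6R,8S)-4,5-epoxy-8,13-bis(PMB-oxy)-14-oxogermacra-1(10),7(11)-dien-12,6-olide | COc1ccc(COCC2=C3[C@@H](OCc4ccc(OC)cc4)C/C(C=O)=C\CC[C@@]4(C)O[C@@H]4[C@@H]3OC2=O)cc1 | intermediate
32 | (4R,5R,6R,8S)-4,5-epoxy-8,13-dihydroxy-14-oxogermacra-1(10),7(11)-dien-12,6-olide | OCC1=C2[C@@H](O)C/C(C=O)=C\CC[C@@]3(C)O[C@@H]3[C@@H]2OC1=O | intermediate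
33 | (4R,5R,6R,8S)-13-acetoxy-4,5-epoxy-8-hydroxy-14-oxogermacra-1(10),7(11)-dien-12,6-olide | CC(=O)OCC1=C2[C@@H](O)C/C(C=O)=C\CC[C@@]3(C)O[C@@H]3[C@@H]2OC1=O | intermediate
34 | CNP0289605.1, (4R,5R,6R,8S)-13-acetoxy-4,5-epoxy-8-(3-methylbutanoyloxy)-14-oxogermacra-1(10),7(11)-dien-12,6-olide | CC(=O)OCC1=C2[C@@H](OC(=O)CC(C)C)C/C(C=O)=C\CC[C@@]3(C)O[C@@H]3[C@@H]2OC1=O | target

Total step count: 23. Longest linear sequence: 18 steps (1–5, 7–9, 12–16, 19–23).

Steps most likely to fail

Step 15 (Proposed new method). What may go wrong: after ionisation and loss of CO2 the enolate may be protonated or captured by a second molecule before the transannular C8–C9 bond forms, or the two enolate faces may not be differentiated. Fallback with known chemistry, setting out from 21 and returning at 26: 21 is heated with excess 2-(trimethylsilyl)ethanol in toluene so that the acylketene is trapped intermolecularly as the 2-(trimethylsilyl)ethyl β-keto ester F1. The C9 hydroxyl is then converted with methyl chloroformate/pyridine into the allylic methyl carbonate F2. Pd(PPh3)4/dppe in THF at high dilution closes the ring directly by intramolecular Tsuji–Trost C-allylation of the doubly stabilised β-keto ester enolate, an established route to medium and large carbocycles, to give the ten-membered 8-carboxylate F3. Buffered TBAF then removes the silylethyl ester (with decarboxylation) and the C6 silyl ether in one operation and gives 26. C8 is then set by protonation of the enol, so 26 may be accompanied by its 8-epimer F4, which is separated and recycled by mild base equilibration through the enol.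

Step 14. What may go wrong: at the temperature needed to release the acylketene from the α-alkoxy tert-butyl ester, intermolecular trapping (oligomers) or thermal degradation of the enal and epoxide may outrun the twelve-membered ring closure. Fallback, setting out from 14 and returning at 23: the acylketene is generated from the more robust 14 and trapped with excess 2-methylpropane-2-thiol to give the S-tert-butyl β-keto thioester F5. Lemieux–Johnson cleavage gives the thioester aldehyde F6, Wittig reaction with 19 gives the thioester enal silyl ether F7, and buffered HF·pyridine gives the thioester enal alcohol F8, as in steps 9, 12 and 13. The ring is then closed at room temperature by thiophilic activation of the thioester (AgOCOCF3, Na2HPO4, benzene, high dilution), a thiol-ester macrolactonisation that gives 23 without heating.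

Step 3. What may go wrong: poor facial selectivity in the addition to the α,β-epoxy aldehyde (competition between the Felkin–Anh and chelated or Cornforth-type transition states) would leave much of the C6 epimer. Fallback, setting out from 6 as obtained (its mixture with the C6 epimer) and returning at 6: the carbinol mixture is oxidised (SO3·pyridine, DMSO, Et3N) to the epoxy ketone F9. Reduction with Zn(BH4)2 in Et2O at −20 °C, in which zinc chelates the carbonyl and epoxide oxygens and hydride arrives from the open face, should give the erythro (anti) epoxy alcohol, i.e. 6.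

Further compounds
F1 | step 15 | 2-(trimethylsilyl)ethyl ester analogue of 21 | O=C/C(CO)=C/CC[C@@]1(C)O[C@@H]1[C@@H](C(=O)C(OCc2ccc(OC)cc2)C(=O)OCC[Si](C)(C)C)O[Si](C)(C)C(C)(C)C
F2 | step 15 | C9 methyl carbonate of F1 | O=C/C(COC(=O)OC)=C/CC[C@@]1(C)O[C@@H]1[C@@H](C(=O)C(OCc2ccc(OC)cc2)C(=O)OCC[Si](C)(C)C)O[Si](C)(C)C(C)(C)C
F3 | step 15 | ten-membered 8-[2-(trimethylsilyl)ethoxycarbonyl] ketone (C8 quaternary, unspecified) | O=C/C1=C/CC[C@@]2(C)O[C@@H]2[C@H](O[Si](C)(C)C(C)(C)C)C(=O)C(OCc3ccc(OC)cc3)(C(=O)OCC[Si](C)(C)C)C1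
F4 | step 15 | 8-epimer of 26 | O=C/C1=C/CC[C@@]2(C)O[C@@H]2[C@H](O)C(=O)[C@H](OCc3ccc(OC)cc3)C1
F5 | step 14 | S-tert-butyl thioester analogue of 14 | CC(C)=CCC[C@@]1(C)O[C@@H]1[C@@H](C(=O)C(OCc2ccc(OC)cc2)C(=O)SC(C)(C)C)O[Si](C)(C)C(C)(C)C
F6 | step 14 | S-tert-butyl thioester analogue of 15 | O=CCC[C@@]1(C)O[C@@H]1[C@@H](C(=O)C(OCc2ccc(OC)cc2)C(=O)SC(C)(C)C)O[Si](C)(C)C(C)(C)C
F7 | step 14 | S-tert-butyl thioester analogue of 20 | O=C/C(CO[Si](CC)(CC)CC)=C/CC[C@@]1(C)O[C@@H]1[C@@H](C(=O)C(OCc2ccc(OC)cc2)C(=O)SC(C)(C)C)O[Si](C)(C)C(C)(C)C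
F8 | step 14 | S-tert-butyl thioester analogue of 21 | O=C/C(CO)=C/CC[C@@]1(C)O[C@@H]1[C@@H](C(=O)C(OCc2ccc(OC)cc2)C(=O)SC(C)(C)C)O[Si](C)(C)C(C)(C)C
F9 | step 3 | (1,3-dithian-2-yl)[(2S,3R)-3-methyl-3-(4-methylpent-3-en-1-yl)oxiran-2-yl]methanone | CC(C)=CCC[C@@]1(C)O[C@@H]1C(=O)C2SCCCS2
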